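**Direct plan and its weak points**

A direct plan would tether 3-methylfuran to an α,β-epoxy ketone (A1) and close cyclopentane and cycloheptenone together by an intramolecular (4+3) cycloaddition of its epoxy enolsilane, giving the oxa-bridged tricycle A2.
It would then open the oxygen bridge reductively to hydroxy ketone A3 and finish by Evans–Tishchenko reduction with a silyl-protected vanillin and desilylation.
Weak point 1, the reductive opening of the oxa-bridge of A2: the regioselective ionisation and hydride transfer have no precedent, BF3 is used beside a tertiary silyl ether, and the product is a β-hydroxy ketone whose C5–H lies between the ketone and the new alkene.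
Weak point 2, the seven-step linear run-up to A1: most of it is oxidation-state traffic (ester, alcohol, aldehyde, alcohol, ketone) that closes no ring and sets only C4.
Weak point 3, the cycloaddition and the late Tishchenko step: the first must invert an epoxide carbon and set C1, C5, C7 and C8 through one transition state; the second runs on the β,γ-unsaturated, doubly enolisable A3.

**Retrosynthetic overview of the new route**

Ring B (seven-membered: C1, C5–C10) carries 10-Me, 7-iPr and O8 in the pattern of thymol (Me para to iPr, O ortho to iPr), so C1 and C6–C10 are bought as the benzene ring of thymol methyl ether 1.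
Key disconnection: C5–C1 and C5–C6 are formed and C1–C6 is cleaved when the carbenoid carbon C5 of diazoketone 8 (three steps from 1) inserts into the arene in an enantioselective intramolecular Büchner ring expansion.
Ring order: the aromatic six-membered ring comes first; ring A (cyclopentanone) and ring B arise together in 10, with C1=C10 in place and the aryl ether as the latent C8 carbonyl.
C5 is set by the catalyst; C4 (organocerium addition), C6/C7 (boron-tethered oxa-Michael addition from O4) and C8 (hydroxyl-directed reduction) are relayed from it.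
There is no oxa-bridge to cleave, no chain assembly with redox shuffling and no epoxide inversion; the only protecting group is the phenolic acetate of the acid.

Key step: step 4

Remarks on the chemistry: guaiane numbering is used for atoms (C1 sp2 ring fusion, C4 carbinol, C5 ring-fusion CH, C6 CHOH, C7 CH-iPr, C8 CH–O-acyl, C9 CH2, C10 C-Me). The enantiomer of the copper–bis(oxazoline) catalyst that gives 10 is used in step 4.

**Route**

Step 1
Reactants: 1 1-methoxy-5-methyl-2-(propan-2-yl)benzene (thymol methyl ether)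
Product: 2 4-methoxy-2-methyl-5-(propan-2-yl)benzaldehyde
Conditions: Cl2CHOMe (1.2 equiv), TiCl4 (2 equiv), CH2Cl2, −10 → 0 °C; H2O
Reagents that add atoms: dichloromethyl methyl ether COC(Cl)Cl; water O
Why: Rieche formylation should go to the position para to the methoxy group (ortho to the methyl), the most activated and least hindered site of the ring; no stereocentre.

Step 2
Reactants: 2 4-methoxy-2-methyl-5-(propan-2-yl)benzaldehyde; 3 2,2-dimethyl-1,3-dioxane-4,6-dione (Meldrum's acid)
Product: 6 3-[4-methoxy-2-methyl-5-(propan-2-yl)phenyl]propanoic acid, via arylidene Meldrum's acid 4 (not isolated), via benzyl Meldrum's acid 5 (not isolated)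
Conditions: 3 (1.05 equiv), HCO2H/Et3N (5:2), 95 °C; then H2O, 100 °C; aq. HCl
Reagents that add atoms: water O
Why: Knoevenagel condensation, conjugate transfer hydrogenation by formate and hydrolysis–decarboxylation of the Meldrum's acid unit should run in one pot to the arylpropanoic acid; no stereocentre.

Step 3
Reactants: 6 3-[4-methoxy-2-methyl-5-(propan-2-yl)phenyl]propanoic acid
Product: 8 1-diazo-4-[4-methoxy-2-methyl-5-(propan-2-yl)phenyl]butan-2-one, via acid chloride 7 (not isolated)
Conditions: (COCl)2, DMF (cat.), CH2Cl2, 0 °C → rt, evaporate; CH2N2 (3 equiv), Et2O, 0 °C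
Reagents that add atoms: diazomethane C=[N+]=[N-]
Why: Acylation of diazomethane by the acid chloride (first stage of an Arndt–Eistert sequence) gives the terminal diazoketone, the excess diazomethane taking up the hydrogen chloride.

Step 4
Reactants: 8 1-diazo-4-[4-methoxy-2-methyl-5-(propan-2-yl)phenyl]butan-2-one
Product: 10 (8aR)-6-methoxy-4-methyl-7-(propan-2-yl)-3,8a-dihydroazulen-1(2H)-one, via norcaradiene 9 (not isolated)
Conditions: Cu(MeCN)4PF6 (5 mol %), 2,2'-(propane-2,2-diyl)bis(4-phenyl-4,5-dihydro-1,3-oxazole) (6 mol %; C2-symmetric, in the antipode that leads to the (8aR) ketone), NaB[3,5-(CF3)2C6H3]4 (6 mol %), CH2Cl2, reflux, slow addition of 8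
Reagents that add atoms: none
Why: The copper carbenoid formed from 8 adds its carbon (C5) across the C1–C6 π bond of the arene (C1 is the ipso carbon, para to the methoxy group and the most nucleophilic site; C6 is the unsubstituted ortho carbon) to give norcaradiene 9, whose 6π disrotatory ring opening cleaves C1–C6 and delivers cycloheptatriene 10. The closest known reaction type is the enantioselective intramolecular Büchner reaction of 1-diazo-4-arylbutan-2-ones under monovalent copper–bis(oxazoline) catalysis. The cyclopentanone closes by C5–C1 bond formation through the three-atom tether, and the seven-membered ring arises by one-carbon expansion of the benzene ring (C5–C6 formed, C1–C6 broken), so the C1=C10, C8=C9 and C6=C7 bonds of the triene are the former aromatic π bonds. The only new stereocentre, C5, is set by the chiral ligand, which differentiates the two enantiotopic faces of the arene at the C1–C6 bond. The step needs addition at C1–C6 and not at C1–C10, which the methyl group on C10 should secure by blocking that side, and it needs electrocyclic opening of 9 instead of acid-induced rearrangement to a 2-tetralone, which the neutral copper catalyst and acid-free conditions should secure.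

Step 5
Reactants: 10 (8aR)-6-methoxy-4-methyl-7-(propan-2-yl)-3,8a-dihydroazulen-1(2H)-one
Product: 12 (3S,3aR)-3-hydroxy-3,8-dimethyl-5-(propan-2-yl)-2,3,3a,7-tetrahydroazulen-6(1H)-one, via tertiary alcohol 11 (not isolated)
Conditions: MeLi, CeCl3, THF, −78 °C; then 0.5 M aq. (CO2H)2, THF, 0 °C
Reagents that add atoms: methyllithium [Li]C; water O
Why: The weakly basic organocerium reagent should add 1,2 without enolising C5–H and anti to C6 (the ring substituent on the α-carbon), so the methyl group ends cis to H5 (4S), and kinetic protonation of the dienol ether at C9 on mild acid hydrolysis (as for Birch-type dienol ethers) should unveil the C8 ketone conjugated with C6=C7 while C1=C10 stays in place.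

Step 6
Reactants: 12 (3S,3aR)-3-hydroxy-3,8-dimethyl-5-(propan-2-yl)-2,3,3a,7-tetrahydroazulen-6(1H)-one
Product: 14 (3S,3aS,4S,5S)-3,4-dihydroxy-3,8-dimethyl-5-(propan-2-yl)-2,3,3a,4,5,7-hexahydroazulen-6(1H)-one, via cyclic phenylboronate 13 (not isolated)
Conditions: PhB(OH)2 (1.5 equiv), DABCO (20 mol %), 4 Å MS, toluene, rt; then 30 % H2O2, pH 7 phosphate buffer, THF, 0 °C
Reagents that add atoms: phenylboronic acid OB(O)c1ccccc1
Why: In this boronic-acid-tethered oxa-Michael addition of a δ-hydroxy enone the hemiester of the tertiary 4-OH delivers its B–OH oxygen to C6, which can close the six-membered dioxaborinane only on the face of O4 (O6 cis to O4), and protonation of the enol at C7 anti to the new C6–O bond (trans-diaxial-type addition) should place the isopropyl group cis to O6 before buffered peroxide frees the diol.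

Step 7
Reactants: 14 (3S,3aS,4S,5S)-3,4-dihydroxy-3,8-dimethyl-5-(propan-2-yl)-2,3,3a,4,5,7-hexahydroazulen-6(1H)-one
Product: 15 (3S,3aS,4R,5R,6S)-3,8-dimethyl-5-(propan-2-yl)-1,2,3,3a,4,5,6,7-octahydroazulene-3,4,6-triol
Conditions: Me4NBH(OAc)3 (5 equiv), MeCN/AcOH (1:1), −30 °C
Reagents that add atoms: none
Why: In the Evans–Saksena reduction the acetoxyborohydride bound to O6 should transfer hydride intramolecularly to the C8 carbonyl on the face of O6, giving the anti-1,3-diol (8S) and ending the epimerisability of C7.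

Step 8
Reactants: 15 (3S,3aS,4R,5R,6S)-3,8-dimethyl-5-(propan-2-yl)-1,2,3,3a,4,5,6,7-octahydroazulene-3,4,6-triol; 16 4-(acetyloxy)-3-methoxybenzoic acid
Product: 18 (3S,3aS,4R,5S,6S)-3,4-dihydroxy-3,8-dimethyl-5-(propan-2-yl)-1,2,3,3a,4,5,6,7-octahydroazulen-6-yl 4-hydroxy-3-methoxybenzoate (CNP0299353.1), via acetyl-protected ester 17 (not isolated)
Conditions: 16 (1.1 equiv), EDC·HCl, DMAP (10 mol %), CH2Cl2, −20 → 0 °C; then pyrrolidine (3 equiv), 0 °C
Reagents that add atoms: none
Why: Steglich esterification should go to the less hindered secondary 8-OH (6-OH is flanked by the ring-fusion carbon C5 and the isopropyl-bearing C7, the tertiary 4-OH is inert), and aminolysis of the phenolic acetate by pyrrolidine is much faster than attack on the alkyl benzoate, so no stereocentre is touched.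

**Compound list**

1 | 1-methoxy-5-methyl-2-(propan-2-yl)benzene (thymol methyl ether) | COc1cc(C)ccc1C(C)C | starting material
2 | 4-methoxy-2-methyl-5-(propan-2-yl)benzaldehyde | COc1cc(C)c(C=O)cc1C(C)C | intermediate
3 | 2,2-dimethyl-1,3-dioxane-4,6-dione (Meldrum's acid) | CC1(C)OC(=O)CC(=O)O1 | starting material
4 | 5-{[4-methoxy-2-methyl-5-(propan-2-yl)phenyl]methylidene}-2,2-dimethyl-1,3-dioxane-4,6-dione | COc1cc(C)c(C=C2C(=O)OC(C)(C)OC2=O)cc1C(C)C | intermediate
5 | 5-{[4-methoxy-2-methyl-5-(propan-2-yl)phenyl]methyl}-2,2-dimethyl-1,3-dioxane-4,6-dione | COc1cc(C)c(CC2C(=O)OC(C)(C)OC2=O)cc1C(C)C | intermediate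
6 | 3-[4-methoxy-2-methyl-5-(propan-2-yl)phenyl]propanoic acid | COc1cc(C)c(CCC(=O)O)cc1C(C)C | intermediate
7 | 3-[4-methoxy-2-methyl-5-(propan-2-yl)phenyl]propanoyl chloride | COc1cc(C)c(CCC(=O)Cl)cc1C(C)C | intermediate
8 | 1-diazo-4-[4-methoxy-2-methyl-5-(propan-2-yl)phenyl]butan-2-one | COc1cc(C)c(CCC(=O)C=[N+]=[N-])cc1C(C)C | intermediate
9 | (1R,5R,6R)-8-methoxy-10-methyl-7-(propan-2-yl)tricyclo[4.4.0.0(1,5)]deca-7,9-dien-4-one (norcaradiene valence tautomer of 10) | COC1=C(C(C)C)[C@@H]2[C@H]3C(=O)CC[C@@]23C(C)=C1 | intermediate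
10 | (8aR)-6-methoxy-4-methyl-7-(propan-2-yl)-3,8a-dihydroazulen-1(2H)-one | COC1=CC(C)=C2CCC(=O)[C@@H]2C=C1C(C)C | intermediate
11 | (1S,8aR)-6-methoxy-1,4-dimethyl-7-(propan-2-yl)-1,2,3,8a-tetrahydroazulen-1-ol | COC1=CC(C)=C2CC[C@](C)(O)[C@@H]2C=C1C(C)C | intermediate
12 | (3S,3aR)-3-hydroxy-3,8-dimethyl-5-(propan-2-yl)-2,3,3a,7-tetrahydroazulen-6(1H)-one | O=C1CC(C)=C2CC[C@](C)(O)[C@@H]2C=C1C(C)C | intermediate
13 | cyclic phenylboronate of 14 (2-phenyl-1,3,2-dioxaborinane ring through O4–B–O6, cis-fused across C4–C5–C6) | O=C1CC(C)=C2CC[C@]3(C)OB(c4ccccc4)O[C@@H]([C@H]23)[C@@H]1C(C)C | intermediate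
14 | (3S,3aS,4S,5S)-3,4-dihydroxy-3,8-dimethyl-5-(propan-2-yl)-2,3,3a,4,5,7-hexahydroazulen-6(1H)-one | O=C1CC(C)=C2CC[C@](C)(O)[C@@H]2[C@H](O)[C@@H]1C(C)C | intermediate
15 | (3S,3aS,4R,5R,6S)-3,8-dimethyl-5-(propan-2-yl)-1,2,3,3a,4,5,6,7-octahydroazulene-3,4,6-triol | O[C@H]1CC(C)=C2CC[C@](C)(O)[C@@H]2[C@H](O)[C@@H]1C(C)C | intermediate
16 | 4-(acetyloxy)-3-methoxybenzoic acid | COc1cc(C(=O)O)ccc1OC(C)=O | starting material
17 | (3S,3aS,4R,5S,6S)-3,4-dihydroxy-3,8-dimethyl-5-(propan-2-yl)-1,2,3,3a,4,5,6,7-octahydroazulen-6-yl 4-(acetyloxy)-3-methoxybenzoate | COc1cc(C(=O)O[C@H]2CC(C)=C3CC[C@](C)(O)[C@@H]3[C@H](O)[C@@H]2C(C)C)ccc1OC(C)=O | intermediate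
18 | (3S,3aS,4R,5S,6S)-3,4-dihydroxy-3,8-dimethyl-5-(propan-2-yl)-1,2,3,3a,4,5,6,7-octahydroazulen-6-yl 4-hydroxy-3-methoxybenzoate (CNP0299353.1) | COc1cc(C(=O)O[C@H]2CC(C)=C3CC[C@](C)(O)[C@@H]3[C@H](O)[C@@H]2C(C)C)ccc1O | target

**Step count and risks**

Total step count: 8. Longest linear sequence: 8 steps (from 1).

Steps most likely to fail:

Step 4. The copper catalyst may discriminate the two faces of this trisubstituted arene poorly, and partial attack at the methyl-bearing ortho carbon would erode the result further. Setting out from 8, the ring expansion would then be run without asymmetric induction (Rh2(OAc)4, CH2Cl2, rt) to racemic ketone F1. NaBH4 in MeOH at 0 °C would reduce it anti to the seven-membered ring to racemic alcohol F2. Lipase-catalysed acetylation (Candida antarctica lipase B, vinyl acetate, MTBE) is expected to acetylate the (1R,8aS) enantiomer to acetate F4 and to leave the (1S,8aR) alcohol F3. Dess–Martin periodinane would oxidise F3 back to 10, where the route is rejoined.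

Step 6. Conjugate addition to the α-branched ring enone may be slow, the amine may move the C1=C10 alkene into conjugation, and protonation at C7 may occur from the wrong face. Setting out from 12, a copper-catalysed conjugate borylation (CuCl, (R)-BINAP, NaOtBu (cat.), bis(pinacolato)diboron, MeOH, THF, 0 °C; ligand antipode chosen to match the substrate) would give β-boryl ketone F5 under catalyst control of the C6 face. NaBO3·4H2O in THF/H2O would oxidise the C–B bond with retention and return to 14.

Step 8. The acylating agent may not discriminate enough between the secondary 6- and 8-hydroxyls, and 1,3-acyl migration may follow. Setting out from 15, PhB(OH)2 (1.0 equiv, toluene, 4 Å MS) would mask the cis-4,6-diol as phenylboronate F6, leaving only 8-OH free. Esterification with 16 (EDC·HCl, DMAP) would give acylated boronate F7, and exchange with pinacol would release 17, which pyrrolidine converts into 18 as in the main route.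

**Further compounds**

F1 | step 4 | rac-6-methoxy-4-methyl-7-(propan-2-yl)-3,8a-dihydroazulen-1(2H)-one | COC1=CC(C)=C2CCC(=O)C2C=C1C(C)C
F2 | step 4 | rac-(1S,8aR)-6-methoxy-4-methyl-7-(propan-2-yl)-1,2,3,8a-tetrahydroazulen-1-ol (racemate, relative configuration as in F3) | COC1=CC(C)=C2CCC(O)C2C=C1C(C)C
F3 | step 4 | (1S,8aR)-6-methoxy-4-methyl-7-(propan-2-yl)-1,2,3,8a-tetrahydroazulen-1-ol | COC1=CC(C)=C2CC[C@H](O)[C@@H]2C=C1C(C)C
F4 | step 4 | (1R,8aS)-6-methoxy-4-methyl-7-(propan-2-yl)-1,2,3,8a-tetrahydroazulen-1-yl acetate | COC1=CC(C)=C2CC[C@@H](OC(C)=O)[C@H]2C=C1C(C)C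
F5 | step 6 | (3S,3aR,4S,5R)-3-hydroxy-3,8-dimethyl-5-(propan-2-yl)-4-(4,4,5,5-tetramethyl-1,3,2-dioxaborolan-2-yl)-2,3,3a,4,5,7-hexahydroazulen-6(1H)-one | O=C1CC(C)=C2CC[C@](C)(O)[C@@H]2[C@H](B3OC(C)(C)C(C)(C)O3)[C@@H]1C(C)C
F6 | step 8 | 4,6-O-phenylboronate of 15 (dioxaborinane through O4–B–O6, 8-OH free) | O[C@H]1CC(C)=C2CC[C@]3(C)OB(c4ccccc4)O[C@@H]([C@H]23)[C@@H]1C(C)C
F7 | step 8 | 4,6-O-phenylboronate of 17 | COc1cc(C(=O)O[C@H]2CC(C)=C3CC[C@]4(C)OB(c5ccccc5)O[C@@H]([C@H]34)[C@@H]2C(C)C)ccc1OC(C)=O
A1 | direct plan | 3-methyl-1-[(2S,3S)-3-methyl-3-[2-(3-methylfuran-2-yl)ethyl]oxiran-2-yl]butan-1-one | CC(C)CC(=O)[C@H]1O[C@@]1(C)CCc1occc1C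
A2 | direct plan | (1S,4S,5R,7R,8S)-4,10-dimethyl-7-(propan-2-yl)-4-[(triethylsilyl)oxy]-11-oxatricyclo[6.2.1.0(1,5)]undec-9-en-6-one | O1[C@H]2C=C(C)[C@@]13CC[C@](C)(O[Si](CC)(CC)CC)[C@@H]3C(=O)[C@@H]2C(C)C
A3 | direct plan | (3S,3aR,5R,6S)-6-hydroxy-3,8-dimethyl-5-(propan-2-yl)-3-[(triethylsilyl)oxy]-2,3,3a,5,6,7-hexahydroazulen-4(1H)-one | O[C@H]1CC(C)=C2CC[C@](C)(O[Si](CC)(CC)CC)[C@@H]2C(=O)[C@@H]1C(C)C
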